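**Strategy.** The route rests on cutting the aryl ether O–C bond at the fully substituted carbon shared by the cyclopentane and the six-membered ring of the carane. That carbon lies 1,3 across the cyclopentane from the methyl-bearing quaternary carbon that holds the benzylic CH(aryl)(isobutyl) arm, so an ortho phenol oxygen can reach it from one face only. A cobalt-hydride hydrogen-atom-transfer hydroalkoxylation of the cyclopentene C=C in a C-alkylated diformylphloroglucinol (30) forms this bond, closes the bridged oxepane and sets the last stereocentre, giving the target without protecting groups. The precursor comes from an Ireland–Claisen rearrangement, a carbene cyclopropanation and a hydride delivery anti to the cyclopropane.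

Key step: step 21

Locants for the tricyclic compounds (cyclopropa[e]indene numbering): C1 = CMe2; C1a and C6b = cyclopropane CH (C6b next to the ring fusion); C2 = CH2 or C=O; C3 = carbon bearing CH3; C3a = ring-fusion carbon that becomes C–O; C4, C5 = the other two five-ring carbons; C6 = quaternary carbon bearing CH3 and the arm; C6a = ring-fusion CH. In every tricyclic compound the cyclopropane is cis-fused, H-6a is cis to C1 and to the arm on C6, and the benzylic carbon is R.

Assumption: the Ireland–Claisen rearrangement of the cyclopentenyl arylacetate is taken to pass through the boat-like transition state usual for cycloalkenyl esters, with the aryl group cis to the silyloxy group of the ketene acetal; this fixes the (S)-cyclopentenol as the required enantiomer.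

Step 1
Reactants: 1 3-methylcyclopent-2-en-1-one
Product: 2 (1S)-3-methylcyclopent-2-en-1-ol
Conditions: (R)-Me-CBS (10 mol %), BH3·SMe2, THF, −20 °C; MeOH
Reagents that add atoms: none
Why: Corey–Bakshi–Shibata reduction is 1,2-selective and, with the alkenyl side acting as the large group, the (R)-oxazaborolidine should give the (S)-carbinol, the one stereocentre from which all others are relayed.

Step 2
Reactants: 2 (1S)-3-methylcyclopent-2-en-1-ol; 3 (2,4,6-trimethoxyphenyl)acetic acid
Product: 4 (1S)-3-methylcyclopent-2-en-1-yl (2,4,6-trimethoxyphenyl)acetate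
Conditions: DCC, DMAP (cat.), CH2Cl2, 0 °C → rt
Reagents that add atoms: none
Why: Steglich esterification acylates the acid-labile allylic alcohol under neutral conditions without touching the carbinol centre.

Step 3
Reactants: 4 (1S)-3-methylcyclopent-2-en-1-yl (2,4,6-trimethoxyphenyl)acetate
Product: 7 (2R)-2-[(1R)-1-methylcyclopent-2-en-1-yl]-2-(2,4,6-trimethoxyphenyl)acetic acid, via silyl ketene acetal 5 (not isolated), via trimethylsilyl ester 6 (not isolated)
Conditions: LDA, THF, −78 °C; TMSCl, −78 °C → rt, then 60 °C; aq. HCl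
Reagents that add atoms: none
Why: Ireland–Claisen rearrangement, in which the arylacetate gives the ketene acetal with aryl cis to OSiMe3, the boat-like transition state keeps the aryl group away from the ring and the C–O chirality is transferred suprafacially, so the quaternary and the benzylic carbon are set together with the relative and absolute configuration of the target arm.

Step 4
Reactants: 7 (2R)-2-[(1R)-1-methylcyclopent-2-en-1-yl]-2-(2,4,6-trimethoxyphenyl)acetic acid
Product: 8 (2R)-2-[(1R)-3-hydroxy-1-methylcyclopentyl]-2-(2,4,6-trimethoxyphenyl)ethan-1-ol (both C3 carbinol epimers)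
Conditions: BH3·THF (excess), THF, 0 °C → rt; NaOH, H2O2
Reagents that add atoms: hydrogen peroxide, OO
Why: Borane reduces the carboxylic acid to the primary alcohol and hydroborates the cyclopentene with boron on the carbon remote from the quaternary centre (hydroboration–oxidation); the new carbinol configuration is irrelevant because it is oxidised in step 5.

Step 5
Reactants: 8 (2R)-2-[(1R)-3-hydroxy-1-methylcyclopentyl]-2-(2,4,6-trimethoxyphenyl)ethan-1-ol
Product: 9 (2R)-2-[(1R)-1-methyl-3-oxocyclopentyl]-2-(2,4,6-trimethoxyphenyl)acetaldehyde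
Conditions: Dess–Martin periodinane (2.5 equiv), NaHCO3, CH2Cl2, rt
Reagents that add atoms: none
Why: Dess–Martin oxidation converts both alcohols under buffered, non-basic conditions that should not epimerise the α-aryl aldehyde.

Step 6
Reactants: 9 (2R)-2-[(1R)-1-methyl-3-oxocyclopentyl]-2-(2,4,6-trimethoxyphenyl)acetaldehyde
Product: 10 (3R)-3-methyl-3-[(1R)-3-methyl-1-(2,4,6-trimethoxyphenyl)but-2-en-1-yl]cyclopentan-1-one
Conditions: Me2CI2, CrCl2, THF–DMF, rt
Reagents that add atoms: 2,2-diiodopropane, CC(C)(I)I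
Why: Takai–Utimoto alkylidenation with the gem-dichromium reagent olefinates aldehydes but not ketones and is non-basic, so the isobutenyl group should be installed chemoselectively without loss of the benzylic configuration.

Step 7
Reactants: 10 (3R)-3-methyl-3-[(1R)-3-methyl-1-(2,4,6-trimethoxyphenyl)but-2-en-1-yl]cyclopentan-1-one
Product: 11 (3R)-3-methyl-3-[(1R)-3-methyl-1-(2,4,6-trimethoxyphenyl)butyl]cyclopentan-1-one
Conditions: H2 (1 atm), Pt/C, EtOAc, rt
Reagents that add atoms: none
Why: Heterogeneous hydrogenation saturates the only C=C bond to the isobutyl group, platinum being chosen to limit double-bond migration through the benzylic stereocentre.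

Step 8
Reactants: 11 (3R)-3-methyl-3-[(1R)-3-methyl-1-(2,4,6-trimethoxyphenyl)butyl]cyclopentan-1-one
Product: 13 (4S)-4-methyl-4-[(1R)-3-methyl-1-(2,4,6-trimethoxyphenyl)butyl]cyclopent-2-en-1-one, via trimethylsilyl enol ether 12 (not isolated)
Conditions: LDA, THF, −78 °C; TMSCl; then Pd(OAc)2, MeCN, rt
Reagents that add atoms: none
Why: Saegusa–Ito oxidation, in which kinetic enolisation occurs at the CH2 remote from the quaternary carbon and only that side carries a β-hydrogen, so the 4,4-disubstituted cyclopent-2-enone is the single possible enone.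

Step 9
Reactants: 13 (4S)-4-methyl-4-[(1R)-3-methyl-1-(2,4,6-trimethoxyphenyl)butyl]cyclopent-2-en-1-one
Product: 14 2-iodo-4-methyl-4-[(1R)-3-methyl-1-(2,4,6-trimethoxyphenyl)butyl]cyclopent-2-en-1-one (ring centre unchanged from 13)
Conditions: I2, pyridine, CH2Cl2, 0 °C → rt
Reagents that add atoms: iodine, II
Why: Pyridine-mediated α-iodination of the enone (conjugate addition of pyridine, iodination of the enolate, elimination) gives the 2-iodoenone as a cross-coupling handle.

Step 10
Reactants: 14 2-iodo-4-methyl-4-[(1R)-3-methyl-1-(2,4,6-trimethoxyphenyl)butyl]cyclopent-2-en-1-one; 15 tert-butyl 2-bromopropanoate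
Product: 16 tert-butyl 2-{3-methyl-3-[(1R)-3-methyl-1-(2,4,6-trimethoxyphenyl)butyl]-5-oxocyclopent-1-en-1-yl}propanoate (ring centre as in 13; both propanoate α-epimers)
Conditions: 15, Zn, THF; then 14, Pd(dba)2/P(t-Bu)3 (cat.), THF, rt
Reagents that add atoms: none
Why: Negishi coupling of the Reformatsky reagent with the alkenyl iodide joins the propanoate α-carbon to the enone α-carbon; the new α-centre is left as a mixture because it is planarised in step 14.

Step 11
Reactants: 16 tert-butyl 2-{3-methyl-3-[(1R)-3-methyl-1-(2,4,6-trimethoxyphenyl)butyl]-5-oxocyclopent-1-en-1-yl}propanoate; 17 1-bromo-2-methylprop-1-ene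
Product: 18 tert-butyl 2-{4-methyl-4-[(1R)-3-methyl-1-(2,4,6-trimethoxyphenyl)butyl]-5-(2-methylprop-1-en-1-yl)-2-(triethylsilyloxy)cyclopent-1-en-1-yl}propanoate (isobutenyl cis to the ring methyl; α-epimers)
Conditions: 17, Mg, THF; then 16, CuBr·SMe2 (cat.), Et3SiCl, HMPA, THF, −78 → −40 °C; Et3N
Reagents that add atoms: chlorotriethylsilane, CC[Si](Cl)(CC)CC
Why: Silyl chloride-accelerated copper-catalysed conjugate addition should place the isobutenyl group on the β-carbon from the face opposite the bulky benzylic arm (cis to the ring methyl), and trapping the enolate as the silyl enol ether masks the ketone for the carbene step.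

Step 12
Reactants: 18 tert-butyl 2-{4-methyl-4-[(1R)-3-methyl-1-(2,4,6-trimethoxyphenyl)butyl]-5-(2-methylprop-1-en-1-yl)-2-(triethylsilyloxy)cyclopent-1-en-1-yl}propanoate
Product: 21 1-diazo-3-{4-methyl-4-[(1R)-3-methyl-1-(2,4,6-trimethoxyphenyl)butyl]-5-(2-methylprop-1-en-1-yl)-2-(triethylsilyloxy)cyclopent-1-en-1-yl}butan-2-one, via trimethylsilyl ester 19 (not isolated), via acid chloride 20 (not isolated)
Conditions: TMSOTf, 2,6-lutidine, CH2Cl2, 0 °C; (COCl)2, DMF (cat.); CH2N2, Et2O, 0 °C
Reagents that add atoms: diazomethane, C=[N+]=[N-]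
Why: Silyl triflate cleaves the tert-butyl ester to the silyl ester, oxalyl chloride converts this into the acid chloride under neutral conditions that spare the silyl enol ether, and acylation of diazomethane (first stage of the Arndt–Eistert sequence) gives the α-diazoketone.

Step 13
Reactants: 21 1-diazo-3-{4-methyl-4-[(1R)-3-methyl-1-(2,4,6-trimethoxyphenyl)butyl]-5-(2-methylprop-1-en-1-yl)-2-(triethylsilyloxy)cyclopent-1-en-1-yl}butan-2-one
Product: 22 6-[(1R)-3-methyl-1-(2,4,6-trimethoxyphenyl)butyl]-1,1,3,6-tetramethyl-4-(triethylsilyloxy)-1a,3,5,6,6a,6b-hexahydro-1H-cyclopropa[e]inden-2-one (C3a=C4 enol ether; C3 epimers)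
Conditions: Cu(acac)2 (cat.), toluene, 80 °C, slow addition
Reagents that add atoms: none
Why: Intramolecular carbenoid cyclopropanation of the trisubstituted alkene closes the six-membered ring and the cis-fused gem-dimethylcyclopropane at once; allylic 1,3-strain holds H-6a in the alkene plane, so the tethered carbenoid adds on the face away from the quaternary carbon and the cyclopropane ends up cis to H-6a.

Step 14
Reactants: 22 6-[(1R)-3-methyl-1-(2,4,6-trimethoxyphenyl)butyl]-1,1,3,6-tetramethyl-4-(triethylsilyloxy)-1a,3,5,6,6a,6b-hexahydro-1H-cyclopropa[e]inden-2-one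
Product: 23 6-[(1R)-3-methyl-1-(2,4,6-trimethoxyphenyl)butyl]-1,1,3,6-tetramethyl-4-(triethylsilyloxy)-1a,5,6,6a,6b-pentahydro-1H-cyclopropa[e]inden-2-yl trifluoromethanesulfonate (C2=C3 and C3a=C4 diene)
Conditions: KHMDS, THF, −78 °C; PhNTf2
Reagents that add atoms: N-phenylbis(trifluoromethanesulfonimide), O=S(=O)(N(c1ccccc1)S(=O)(=O)C(F)(F)F)C(F)(F)F
Why: The ketone can enolise only toward C3, so O-sulfonylation of the dienolate gives a single enol triflate and at the same time erases the uncontrolled C3 configuration.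

Step 15
Reactants: 23 the C2 enol triflate
Product: 24 triethyl{[6-[(1R)-3-methyl-1-(2,4,6-trimethoxyphenyl)butyl]-1,1,3,6-tetramethyl-1a,5,6,6a,6b-pentahydro-1H-cyclopropa[e]inden-4-yl]oxy}silane (C2=C3 and C3a=C4 diene)
Conditions: Pd(OAc)2, PPh3 (cat.), HCO2H, Bu3N, DMF, 60 °C
Reagents that add atoms: none
Why: Palladium-catalysed formate reduction of the enol triflate removes the oxygen next to the cyclopropane through a vinylpalladium species, avoiding the cyclopropylcarbinyl radical or cation and the epimerising base of other ketone deoxygenations.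

Step 16
Reactants: 24 the silyl dienol ether
Product: 25 6-[(1R)-3-methyl-1-(2,4,6-trimethoxyphenyl)butyl]-1,1,3,6-tetramethyl-1a,2,5,6,6a,6b-hexahydro-1H-cyclopropa[e]inden-4-one (C3=C3a enone)
Conditions: TBAF, AcOH, THF, 0 °C; then DBU, CH2Cl2, rt
Reagents that add atoms: none
Why: Fluoride cleavage of the silyl dienol ether followed by base equilibration should give the conjugated alkylidenecyclopentanone, the only conjugated isomer that proton shifts can reach.

Step 17
Reactants: 25 the C3=C3a enone
Product: 27 6-[(1R)-3-methyl-1-(2,4,6-trimethoxyphenyl)butyl]-1,1,3,6-tetramethyl-1a,2,3,5,6,6a,6b-heptahydro-1H-cyclopropa[e]inden-4-yl trifluoromethanesulfonate (C3a=C4; 3-CH3 cis to C1), via diethoxymethylsilyl enol ether 26 (not isolated)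
Conditions: Cu(OAc)2·H2O, 1,2-bis(diphenylphosphino)benzene (cat.), (EtO)2MeSiH, toluene, rt; then MeLi, THF, 0 °C; PhNTf2
Reagents that add atoms: N-phenylbis(trifluoromethanesulfonimide), O=S(=O)(N(c1ccccc1)S(=O)(=O)C(F)(F)F)C(F)(F)F
Why: Copper hydride conjugate reduction should deliver hydride to C3 from the face opposite the cyclopropane, whose endo methyl shields the other face as in 3-carene, so the 3-methyl group ends up cis to the cyclopropane, and the regiodefined enolate released from its silyl ether by methyllithium is trapped as the C3a=C4 enol triflate.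

Step 18
Reactants: 27 the C4 enol triflate
Product: 28 6-[(1R)-3-methyl-1-(2,4,6-trimethoxyphenyl)butyl]-1,1,3,6-tetramethyl-1a,2,3,5,6,6a,6b-heptahydro-1H-cyclopropa[e]indene (C3a=C4 alkene; 3-CH3 cis to C1)
Conditions: Pd(OAc)2, PPh3 (cat.), HCO2H, Bu3N, DMF, 60 °C
Reagents that add atoms: none
Why: Palladium-catalysed formate reduction of the enol triflate gives the trisubstituted C3a=C4 alkene exactly where the triflate fixed it.

Step 19
Reactants: 28 the trimethoxyaryl alkene
Product: 29 2,4,6-trimethoxy-5-{(1R)-3-methyl-1-[C6 of the tricycle of 28]butyl}benzene-1,3-dicarbaldehyde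
Conditions: n-BuLi, TMEDA, THF, 0 °C; DMF, −78 °C; n-BuLi, −78 → 0 °C; DMF; aq. NH4Cl
Reagents that add atoms: N,N-dimethylformamide, CN(C)C=O
Why: Directed ortho-lithiation occurs at each aryl position flanked by two methoxy groups, and the first DMF adduct persists as a lithium α-amino alkoxide that protects the first formyl group while the second position is lithiated and formylated, a non-acidic alternative to Friedel–Crafts formylation.

Step 20
Reactants: 29 the trimethoxy dialdehyde
Product: 30 2,4,6-trihydroxy-5-{(1R)-3-methyl-1-[C6 of the tricycle of 28]butyl}benzene-1,3-dicarbaldehyde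
Conditions: p-TolSLi, HMPA–toluene, 110 °C; aq. HCl (0 °C)
Reagents that add atoms: none
Why: Thiolate SN2 demethylation is favoured for aryl methyl ethers ortho or para to formyl groups and is non-acidic, so the three phenols should be released without touching the alkene or the cyclopropane.

Step 21
Reactants: 30 the diformylphloroglucinol alkene
Product: 31 CNP0202714.1 (aryl ether from one ortho phenol oxygen to C3a; oxepane bridging C3a and C6; oxygen on the face of the arm)
Conditions: Co(II)(salen) (5 mol %), N-fluoro-2,4,6-trimethylpyridinium triflate, PhSiH3, PhCF3, 0 °C → rt, 0.01 M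
Reagents that add atoms: none
Why: A cobalt(III) hydride formed from the salen complex, the N-fluoropyridinium oxidant and the silane transfers a hydrogen atom to C4, the less substituted alkene carbon, and the tertiary C3a radical is oxidised to an alkylcobalt(IV) or cation-like species that an ortho phenol oxygen captures (radical–polar crossover). The closest known reaction type is the cobalt-catalysed intramolecular Markovnikov hydroalkoxylation of unactivated alkenes by alcohols and phenols, which also forms medium rings. The oxepane closes in a 7-exo mode onto C3a, with C4 left outside the new ring. The C3a configuration is set by the substrate, because the arm on C6 is 1,3 to C3a on the cyclopentane and the oxygen can therefore bond only on the face that carries the arm. The step needs Markovnikov regiochemistry and survival of the cyclopropane and the aldehydes; hydrogen-atom transfer to the trisubstituted alkene secures the first, and the non-acidic conditions, the C6a methine between C3a and the cyclopropane, and the hydrogen-bonded formyl groups secure the rest. Either ortho hydroxyl gives the same product, so no protecting group is needed.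

**Compound list**

1 | 3-methylcyclopent-2-en-1-one | CC1=CC(=O)CC1 | starting material
2 | (1S)-3-methylcyclopent-2-en-1-ol | CC1=C[C@@H](O)CC1 | intermediate
3 | (2,4,6-trimethoxyphenyl)acetic acid | COc1cc(OC)c(CC(O)=O)c(OC)c1 | starting material
4 | (1S)-3-methylcyclopent-2-en-1-yl (2,4,6-trimethoxyphenyl)acetate | CC1=C[C@@H](OC(=O)Cc2c(OC)cc(OC)cc2OC)CC1 | intermediate
5 | (Z)-silyl ketene acetal of 4 (aryl cis to OSiMe3) | CC1=C[C@@H](O/C(=C/c2c(OC)cc(OC)cc2OC)O[Si](C)(C)C)CC1 | intermediate
6 | trimethylsilyl (2R)-2-[(1R)-1-methylcyclopent-2-en-1-yl]-2-(2,4,6-trimethoxyphenyl)acetate | C[Si](C)(C)OC(=O)[C@@H](c1c(OC)cc(OC)cc1OC)[C@@]1(C)C=CCC1 | intermediate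
7 | (2R)-2-[(1R)-1-methylcyclopent-2-en-1-yl]-2-(2,4,6-trimethoxyphenyl)acetic acid | OC(=O)[C@@H](c1c(OC)cc(OC)cc1OC)[C@@]1(C)C=CCC1 | intermediate
8 | (2R)-2-[(1R)-3-hydroxy-1-methylcyclopentyl]-2-(2,4,6-trimethoxyphenyl)ethan-1-ol (C3 carbinol epimers) | OC[C@@H](c1c(OC)cc(OC)cc1OC)[C@@]1(C)CC(O)CC1 | intermediate
9 | (2R)-2-[(1R)-1-methyl-3-oxocyclopentyl]-2-(2,4,6-trimethoxyphenyl)acetaldehyde | O=C[C@@H](c1c(OC)cc(OC)cc1OC)[C@@]1(C)CC(=O)CC1 | intermediate
10 | (3R)-3-methyl-3-[(1R)-3-methyl-1-(2,4,6-trimethoxyphenyl)but-2-en-1-yl]cyclopentan-1-one | CC(C)=C[C@@H](c1c(OC)cc(OC)cc1OC)[C@@]1(C)CC(=O)CC1 | intermediate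
11 | (3R)-3-methyl-3-[(1R)-3-methyl-1-(2,4,6-trimethoxyphenyl)butyl]cyclopentan-1-one | CC(C)C[C@@H](c1c(OC)cc(OC)cc1OC)[C@@]1(C)CC(=O)CC1 | intermediate
12 | trimethyl{[(4R)-4-methyl-4-[(1R)-3-methyl-1-(2,4,6-trimethoxyphenyl)butyl]cyclopent-1-en-1-yl]oxy}silane | CC(C)C[C@@H](c1c(OC)cc(OC)cc1OC)[C@@]1(C)CC(O[Si](C)(C)C)=CC1 | intermediate
13 | (4S)-4-methyl-4-[(1R)-3-methyl-1-(2,4,6-trimethoxyphenyl)butyl]cyclopent-2-en-1-one | CC(C)C[C@@H](c1c(OC)cc(OC)cc1OC)[C@@]1(C)CC(=O)C=C1 | intermediate
14 | 2-iodo derivative of 13 | CC(C)C[C@@H](c1c(OC)cc(OC)cc1OC)[C@@]1(C)CC(=O)C(I)=C1 | intermediate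
15 | tert-butyl 2-bromopropanoate (racemic) | CC(Br)C(=O)OC(C)(C)C | starting material
16 | tert-butyl 2-{3-methyl-3-[(1R)-3-methyl-1-(2,4,6-trimethoxyphenyl)butyl]-5-oxocyclopent-1-en-1-yl}propanoate (α-epimers) | CC(C)C[C@@H](c1c(OC)cc(OC)cc1OC)[C@@]1(C)CC(=O)C(C(C)C(=O)OC(C)(C)C)=C1 | intermediate
17 | 1-bromo-2-methylprop-1-ene | CC(C)=CBr | starting material
18 | tert-butyl 2-{4-methyl-4-[(1R)-3-methyl-1-(2,4,6-trimethoxyphenyl)butyl]-5-(2-methylprop-1-en-1-yl)-2-(triethylsilyloxy)cyclopent-1-en-1-yl}propanoate (isobutenyl cis to ring methyl; α-epimers) | CC(C)C[C@@H](c1c(OC)cc(OC)cc1OC)[C@@]1(C)CC(O[Si](CC)(CC)CC)=C(C(C)C(=O)OC(C)(C)C)[C@@H]1C=C(C)C | intermediate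
19 | trimethylsilyl ester corresponding to 18 | CC(C)C[C@@H](c1c(OC)cc(OC)cc1OC)[C@@]1(C)CC(O[Si](CC)(CC)CC)=C(C(C)C(=O)O[Si](C)(C)C)[C@@H]1C=C(C)C | intermediate
20 | acid chloride corresponding to 18 | CC(C)C[C@@H](c1c(OC)cc(OC)cc1OC)[C@@]1(C)CC(O[Si](CC)(CC)CC)=C(C(C)C(Cl)=O)[C@@H]1C=C(C)C | intermediate
21 | 1-diazo-3-{cyclopentenyl unit of 18}butan-2-one | CC(C)C[C@@H](c1c(OC)cc(OC)cc1OC)[C@@]1(C)CC(O[Si](CC)(CC)CC)=C(C(C)C(=O)C=[N+]=[N-])[C@@H]1C=C(C)C | intermediate
22 | tricyclic C2 ketone with C3a=C4 triethylsilyl enol ether (C3 epimers) | CC(C)C[C@@H](c1c(OC)cc(OC)cc1OC)[C@@]1(C)CC(O[Si](CC)(CC)CC)=C2[C@@H]1[C@H]1[C@@H](C(=O)C2C)C1(C)C | intermediate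
23 | tricyclic C2 enol triflate (C2=C3, C3a=C4 diene; 4-OSiEt3) | CC(C)C[C@@H](c1c(OC)cc(OC)cc1OC)[C@@]1(C)CC(O[Si](CC)(CC)CC)=C2[C@@H]1[C@H]1[C@@H](C(OS(=O)(=O)C(F)(F)F)=C2C)C1(C)C | intermediate
24 | tricyclic silyl dienol ether (C2=C3, C3a=C4; 4-OSiEt3) | CC(C)C[C@@H](c1c(OC)cc(OC)cc1OC)[C@@]1(C)CC(O[Si](CC)(CC)CC)=C2[C@@H]1[C@H]1[C@@H](C=C2C)C1(C)C | intermediate
25 | tricyclic C4 ketone with C3=C3a double bond | CC(C)C[C@@H](c1c(OC)cc(OC)cc1OC)[C@@]1(C)CC(=O)C=2[C@@H]1[C@H]1[C@@H](CC=2C)C1(C)C | intermediate
26 | diethoxy(methyl)silyl enol ether (C3a=C4; 3-CH3 cis to C1) | CC(C)C[C@@H](c1c(OC)cc(OC)cc1OC)[C@@]1(C)CC(O[Si](C)(OCC)OCC)=C2[C@@H]1[C@H]1[C@@H](C[C@@H]2C)C1(C)C | intermediate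
27 | tricyclic C4 enol triflate (C3a=C4; 3-CH3 cis to C1) | CC(C)C[C@@H](c1c(OC)cc(OC)cc1OC)[C@@]1(C)CC(OS(=O)(=O)C(F)(F)F)=C2[C@@H]1[C@H]1[C@@H](C[C@@H]2C)C1(C)C | intermediate
28 | 6-[(1R)-3-methyl-1-(2,4,6-trimethoxyphenyl)butyl]-1,1,3,6-tetramethyl-1a,2,3,5,6,6a,6b-heptahydro-1H-cyclopropa[e]indene (C3a=C4) | CC(C)C[C@@H](c1c(OC)cc(OC)cc1OC)[C@@]1(C)CC=C2[C@@H]1[C@H]1[C@@H](C[C@@H]2C)C1(C)C | intermediate
29 | 3,5-diformyl-2,4,6-trimethoxyphenyl analogue of 28 | CC(C)C[C@@H](c1c(OC)c(C=O)c(OC)c(C=O)c1OC)[C@@]1(C)CC=C2[C@@H]1[C@H]1[C@@H](C[C@@H]2C)C1(C)C | intermediate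
30 | 3,5-diformyl-2,4,6-trihydroxyphenyl analogue of 28 (key-step precursor) | CC(C)C[C@@H](c1c(O)c(C=O)c(O)c(C=O)c1O)[C@@]1(C)CC=C2[C@@H]1[C@H]1[C@@H](C[C@@H]2C)C1(C)C | intermediate
31 | CNP0202714.1 | CC(C)C[C@H]1c2c(O)c(C=O)c(O)c(C=O)c2O[C@]23CC[C@@]1(C)[C@H]2[C@H]1[C@@H](C[C@@H]3C)C1(C)C | target

**Step count and risk**

Total steps: 21. Longest linear sequence: 21 steps (1 → 31); compounds 3, 15 and 17 enter as commercial inputs.

Steps most likely to fail:

Step 21. Closure of the seven-membered ether on the crowded face may be slower than quenching of the tertiary radical or cation, which would lead to net reduction of the alkene or its migration to a tetrasubstituted position. The fallback is a two-stage Markovnikov hydroalkoxylation by selenoetherification. It sets out from 30: PhSeCl with K2CO3 in CH2Cl2 at −78 °C should give, through reversible seleniranium formation and attack of the phenol oxygen at the tertiary carbon, the 4-phenylselanyl ether F1. Radical deselenation with Bu3SnH and AIBN in toluene at 80 °C then rejoins the route at 31.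

Step 17. The tetrasubstituted enone may resist copper hydride addition, undergo 1,2-reduction, or take up hydride without facial discrimination. The fallback is a dissolving-metal reduction with enolate trapping. It sets out from 25: lithium in liquid ammonia–THF at −78 °C with one equivalent of tert-butanol should give the same regiodefined lithium enolate, with protonation at C3 on the face away from the cyclopropane. After removal of ammonia the enolate is sulfonylated with PhNTf2 and the route is rejoined at 27; no new compound is made (F0).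

Step 19. The second metalation may stay incomplete, or butyllithium may attack the masked aldehyde, so that formylation stops at the mono-aldehyde. The fallback goes through halogen–lithium exchange. It sets out from 28: N-bromosuccinimide (2 equiv) in MeCN at −20 °C should brominate the two free aryl positions to give the dibromide F2. Double bromine–lithium exchange with t-BuLi in THF at −78 °C and a DMF quench rejoins the route at 29.

**Further compounds**

F1 | step 21 | 4-(phenylselanyl) derivative of 31 (selenium trans to the ether oxygen) | CC(C)C[C@H]1c2c(O)c(C=O)c(O)c(C=O)c2O[C@]23[C@@H]([Se]c4ccccc4)C[C@@]1(C)[C@H]2[C@H]1[C@@H](C[C@@H]3C)C1(C)C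
F2 | step 19 | 3,5-dibromo-2,4,6-trimethoxyphenyl analogue of 28 | CC(C)C[C@@H](c1c(OC)c(Br)c(OC)c(Br)c1OC)[C@@]1(C)CC=C2[C@@H]1[C@H]1[C@@H](C[C@@H]2C)C1(C)C
F0 | step 17 | none | none
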